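It is tempting to scale a rate at fixed conversion with the catalyst charged, but at equal partner a flask charged with more precatalyst reaches that conversion sooner, with a smaller share of its precatalyst turned on.

the same everywhere: substrate 0.050 M
- Friday's: partner 0.062 M; precatalyst 70 µM; run made earlier
- Sunday's: partner 0.25 M; precatalyst 70 µM; run made earlier
- Saturday's: partner 0.125 M; precatalyst 100 µM; run made earlier
- flask: partner 0.125 M; precatalyst 70 µM

| run | time / min | product / % | substrate / % |
|---|---|---|---|
| Friday's | 0.333 | 0 | 97.9 |
| Friday's | 0.500 | 0.3 | 96.8 |
| Friday's | 0.667 | 0 | 93.1 |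
| Friday's | 1.00 | 0 | 87.2 |
| Friday's | 1.50 | 0.1 | 75.3 |
| Friday's | 2.50 | 0.8 | 52.1 |
| Friday's | 4.00 | 4.2 | 24.1 |
| Sunday's | 0.200 | 0.1 | 98.2 |
| Sunday's | 0.667 | 0 | 80.6 |
| Sunday's | 1.00 | 1.8 | 66.3 |
| Sunday's | 1.50 | 4.4 | 45.1 |
| Sunday's | 2.50 | 14.8 | 20.6 |
| Sunday's | 3.00 | 21.3 | 13.1 |
| Sunday's | 4.00 | 32.2 | 5.5 |
| Saturday's | 0.333 | 0.4 | 95.2 |
| Saturday's | 1.00 | 0 | 70.8 |
| Saturday's | 2.00 | 5.2 | 34.4 |
| Saturday's | 3.00 | 11.9 | 14.7 |
| Saturday's | 4.00 | 20.4 | 4.9 |

(scatter of a reading: 0.5 percentage points)

- factor on the rate of making product when 30% of the substrate are converted if partner is charged twice over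
- factor on the rate when 30% of the substrate are converted if precatalyst is charged at 800 µM instead



In Saturday's run the pseudo-first-order constant of substrate loss climbs from 0.148 min⁻¹ at the first reading to 1.10 min⁻¹ at the end. Run back, that late line reads as an induction period of 1.25 min. Scaled in proportion to this flask's 70 µM, I take the late constant as 0.769 min⁻¹.

My turn-on number is the first-order loss needed for 30% conversion, divided by the loss that the late constant gives in one induction period: 0.370 here. A small value means the conversion arrives during induction. Assuming an exponential turn-on, I reckon the induction periods elapsed by a short series as √(2n) + n/3, which gives 0.983, an estimated time of 1.23 min and an estimated turned-on share of 0.626.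

Saturday's reading at 1.00 min shows product 0% with 29.2% of the substrate missing, so I freeze the intermediate at equal conversion and take the rate to follow partner times turned-on catalyst. If doubling partner halves the induction period, the number becomes 0.739 and the share 0.768, so my factor is 2.46. That recipe is Sunday's, and the number puts its 30% at 0.917 min, later than 0.667 min and earlier than 1.00 min, the times at which Sunday's substrate reads 80.6% and 66.3%.

The forecast says 1.9 (1.4 to 2.5) for doubled partner and 4.5 (2.5 to 9) for 800 µM of precatalyst, noting that “the catalyst activates slowly”. My doubling factor is higher.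

    free catalyst + open intermediate ⇌ catalyst intermediate (K = 14.2 L mol⁻¹, k = 321 L mol⁻¹ s⁻¹)
    partner + catalyst intermediate → free catalyst + product (k = 22.3 L mol⁻¹ s⁻¹)
    substrate + free catalyst → free catalyst + open intermediate (k = 294 L mol⁻¹ s⁻¹)
    partner + precatalyst → free catalyst + spent reagent (k = 0.0686 L mol⁻¹ s⁻¹)

Doubling partner multiplies the rate at 30% conversion by 2.33. This flask reaches 30% conversion at 1.23 min, and I had reckoned 1.23 min. At 800 µM the number falls to 0.0323 and my reckoned share to 0.233, so charge times share gives 4.25, where the flask gives 3.88.

The readings were computed from invented constants; scatter was added.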